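**Plan**

- Retrosynthesis: the three tert-butyl esters come off last. Then the C1–O8 ketal bond is cut (the tetrahydrofuran ring opens), then the C1=C7 alkene (the seven-membered ring opens), the enol-ether methylene, the C3–O acyl bond to the side-chain acid, the C5–C6 bond (allyl) and the C4–C5 bond (acylation of a tartrate enolate).
- Enabling feature: C1, O2, C3, C4, C5, C6 and C7 of the 2,8-dioxabicyclo[3.2.1]octane form a seven-membered ring that lacks only the C1–O8 bridge. A 2,3,4,5-tetrahydrooxepine with a C1=C7 enol ether and a C5 hydroxyl is therefore one protonation away from the bicycle.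
- Forward, core: D-tartaric acid (C3, C4) → cyclic orthoformate → C4 acylation → C5 allylation → triol → C3 ester with the side-chain acid → methylenation → ring-closing metathesis (oxepene, first ring) → transannular ketalisation (second ring) → triacid.
- Forward, side chain: methyl (S)-3-hydroxy-2-methylpropanoate → iodide → Negishi phenylation → aldehyde → isopropenyl carbinol → Johnson–Claisen rearrangement → acid.
- Stereochemistry: C3 from D-tartaric acid; C4 from enolate attack anti to the neighbouring ring ester; C5 from chelate-controlled allyl addition; C1 from the geometry of the O8 bridge; the side-chain methyl centre from the hydroxy ester; the E-alkene from the chair Claisen transition state.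

Key step: step 16

Remark (assumptions): locants C1–C7, O2 and O8 are those of the bicyclic core of the target and are used for the open-chain intermediates as well. The orthoester carbon of 17, 18 and 20 is expected as a mixture of both configurations and is left undefined, because step 11 removes it.

**Side-chain acid**

Step 1
Reactants: 1 methyl (S)-3-hydroxy-2-methylpropanoate
Product: 2 methyl (R)-3-iodo-2-methylpropanoate
Conditions: I2, PPh3, imidazole, CH2Cl2, 0 °C to rt
Reagents that add atoms: iodine, [I][I]
Why: Appel-type iodination of the primary alcohol through an alkoxyphosphonium iodide; the stereocentre is not involved and only its descriptor changes.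

Step 2
Reactants: 2 methyl (R)-3-iodo-2-methylpropanoate; 3 iodobenzene
Product: 5 methyl (S)-2-methyl-3-phenylpropanoate, via alkylzinc iodide 4 (not isolated)
Conditions: Zn dust (I2-activated), DMF, rt; then 3, Pd2(dba)3 (2.5 mol %), P(o-tol)3 (10 mol %), rt to 40 °C
Reagents that add atoms: none
Why: Zinc insertion gives an ester-chelated alkylzinc iodide that does not β-eliminate, and Negishi coupling with iodobenzene under zerovalent palladium forms the benzylic C–C bond without touching the α-stereocentre.

Step 3
Reactants: 5 methyl (S)-2-methyl-3-phenylpropanoate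
Product: 6 (S)-2-methyl-3-phenylpropanal
Conditions: i-Bu2AlH (1.05 equiv), CH2Cl2, −78 °C; MeOH, then aq. sodium potassium tartrate
Reagents that add atoms: none
Why: Half-reduction of the methyl ester by i-Bu2AlH stops at the aluminium hemiacetal at −78 °C and releases the aldehyde on work-up; the α-stereocentre should survive if the aldehyde is kept away from base and used at once.

Step 4
Reactants: 6 (S)-2-methyl-3-phenylpropanal; 7 isopropenylmagnesium bromide
Product: 8 (3RS,4S)-2,4-dimethyl-5-phenylpent-1-en-3-ol
Conditions: 7 (1.3 equiv), THF, −78 to −40 °C; aq. NH4Cl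
Reagents that add atoms: none
Why: Grignard 1,2-addition to the aldehyde; the carbinol centre forms as a mixture, which does not matter because it becomes sp2 in step 5.

Step 5
Reactants: 8 (3RS,4S)-2,4-dimethyl-5-phenylpent-1-en-3-ol; 9 triethyl orthoacetate
Product: 11 ethyl (4E,6S)-4,6-dimethyl-7-phenylhept-4-enoate, via ketene acetal 10 (not isolated)
Conditions: 9 (6 equiv), EtCO2H (cat.), 140 °C, EtOH distilled off
Reagents that add atoms: none
Why: Johnson–Claisen rearrangement; the mixed ketene acetal rearranges through a chair in which the branched substituent on the carbinol carbon is equatorial, which should give the E-trisubstituted alkene from either carbinol epimer and leaves C6 untouched.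

Step 6
Reactants: 11 ethyl (4E,6S)-4,6-dimethyl-7-phenylhept-4-enoate
Product: 12 (4E,6S)-4,6-dimethyl-7-phenylhept-4-enoic acid
Conditions: LiOH·H2O, THF–MeOH–H2O, rt; then 1 M HCl
Reagents that add atoms: lithium hydroxide, [Li+].[OH-]
Why: Saponification of an unhindered ethyl ester; no stereocentre is α to the carboxyl group.

**Core and end game**

Step 7
Reactants: 13 D-tartaric acid
Product: 14 di-tert-butyl D-tartrate, di-tert-butyl (2S,3S)-2,3-dihydroxybutanedioate
Conditions: O-tert-butyl-N,N'-diisopropylisourea (3 equiv), THF, rt to 40 °C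
Reagents that add atoms: O-tert-butyl-N,N'-diisopropylisourea, CC(C)NC(=NC(C)C)OC(C)(C)C
Why: Esterification with an O-alkylisourea; each carboxylic acid protonates the isourea and the carboxylate captures the tert-butyl group, so the hydroxyls stay free and no strong acid is used.

Step 8
Reactants: 14 di-tert-butyl D-tartrate
Product: 15 di-tert-butyl (4S,5S)-2-methoxy-1,3-dioxolane-4,5-dicarboxylate
Conditions: HC(OMe)3 (3 equiv), PPTS (cat.), toluene, 70 °C, MeOH distilled off
Reagents that add atoms: trimethyl orthoformate, COC(OC)OC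
Why: Acid-catalysed orthoester exchange closes a five-membered cyclic orthoformate on the 1,2-diol; it gives the enolate chemistry the same ring constraint as an isopropylidene ketal but can later be exchanged off at an acidity that tert-butyl esters tolerate, and since the orthoester carbon lies on the twofold axis one compound should result.

Step 9
Reactants: 15 di-tert-butyl (4S,5S)-2-methoxy-1,3-dioxolane-4,5-dicarboxylate; 16 tert-butyl chlorooxoacetate
Product: 18 tert-butyl 2-[(4S,5S)-4,5-bis(tert-butoxycarbonyl)-2-methoxy-1,3-dioxolan-4-yl]-2-oxoacetate, via lithium enolate 17 (not isolated)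
Conditions: commercial LiN(i-Pr)2 (1.05 equiv), THF, −78 °C; enolate cannulated into 16 (1.5 equiv), THF, −78 °C; pH 7 buffer
Reagents that add atoms: none
Why: Claisen-type C-acylation of an ester enolate by an acid chloride; the dioxolane holds the β C–O bond out of alignment with the enolate π system so that β-elimination is slow at −78 °C (the known behaviour of tartrate ketal enolates), the electrophile should enter anti to the ester on the neighbouring ring carbon, which makes the two ring esters cis and sets C4, and the product has no α-hydrogen that could quench unreacted enolate.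

Step 10
Reactants: 18 tert-butyl 2-[(4S,5S)-4,5-bis(tert-butoxycarbonyl)-2-methoxy-1,3-dioxolan-4-yl]-2-oxoacetate; 19 allylmagnesium bromide
Product: 20 tert-butyl (2R)-2-[(4S,5S)-4,5-bis(tert-butoxycarbonyl)-2-methoxy-1,3-dioxolan-4-yl]-2-hydroxypent-4-enoate
Conditions: 19 (1 M in Et2O, 1.2 equiv), CH2Cl2, −78 °C; pH 7 buffer at −78 °C
Reagents that add atoms: none
Why: Grignard addition to the ketone of an α-keto ester, which is far more electrophilic than the hindered tert-butyl ester carbonyls; magnesium is expected to bridge the ketone oxygen and the carbonyl oxygen of the ester on the same ring carbon (six-membered chelate), and in that rotamer the allyl group should enter past the ring oxygen and not past the neighbouring ring C–H, which gives the (R) configuration at C5.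

Step 11
Reactants: 20 tert-butyl (2R)-2-[(4S,5S)-4,5-bis(tert-butoxycarbonyl)-2-methoxy-1,3-dioxolan-4-yl]-2-hydroxypent-4-enoate
Product: 21 tri-tert-butyl (1S,2S,3R)-1,2,3-trihydroxyhex-5-ene-1,2,3-tricarboxylate
Conditions: PPTS (0.2 equiv), MeOH, rt
Reagents that add atoms: none
Why: Acid-catalysed orthoester exchange with the solvent releases the diol and trimethyl orthoformate; orthoesters exchange at an acidity far below that needed to ionise tert-butyl esters, and the tertiary homoallylic alcohol is inert.

Step 12
Reactants: 21 tri-tert-butyl (1S,2S,3R)-1,2,3-trihydroxyhex-5-ene-1,2,3-tricarboxylate; 12 (4E,6S)-4,6-dimethyl-7-phenylhept-4-enoic acid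
Product: 22 tri-tert-butyl (1S,2S,3R)-1-{[(4E,6S)-4,6-dimethyl-7-phenylhept-4-enoyl]oxy}-2,3-dihydroxyhex-5-ene-1,2,3-tricarboxylate
Conditions: EDC·HCl (1.5 equiv), DMAP (0.3 equiv), CH2Cl2, 0 °C to rt
Reagents that add atoms: none
Why: Steglich esterification; only the secondary C3 hydroxyl should be acylated, the two tertiary hydroxyls being too hindered for the acylpyridinium.

Step 13
Reactants: 22 tri-tert-butyl (1S,2S,3R)-1-{[(4E,6S)-4,6-dimethyl-7-phenylhept-4-enoyl]oxy}-2,3-dihydroxyhex-5-ene-1,2,3-tricarboxylate
Product: 23 tri-tert-butyl (1S,2S,3R)-1-{[(4E,6S)-4,6-dimethyl-7-phenylhept-4-enoyl]oxy}-2,3-bis(trimethylsilyloxy)hex-5-ene-1,2,3-tricarboxylate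
Conditions: 1-(trimethylsilyl)imidazole (6 equiv), CH2Cl2, rt to 40 °C
Reagents that add atoms: 1-(trimethylsilyl)imidazole, C[Si](C)(C)n1ccnc1
Why: Silyl transfer from a strong, non-acidic trimethylsilyl donor of the kind used for hindered tertiary alcohols; the hydroxyls are masked so that the organotitanium reagent of step 14 meets no acidic proton, and the tert-butyl esters see no silyl triflate.

Step 14
Reactants: 23 tri-tert-butyl (1S,2S,3R)-1-{[(4E,6S)-4,6-dimethyl-7-phenylhept-4-enoyl]oxy}-2,3-bis(trimethylsilyloxy)hex-5-ene-1,2,3-tricarboxylate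
Product: 24 tri-tert-butyl (1S,2S,3R)-1-{[(5E,7S)-5,7-dimethyl-8-phenylocta-1,5-dien-2-yl]oxy}-2,3-bis(trimethylsilyloxy)hex-5-ene-1,2,3-tricarboxylate
Conditions: Cp2TiMe2 (3 equiv), toluene, 70 °C, dark
Reagents that add atoms: dimethyltitanocene, C[Ti](C)(C1C=CC=C1)C1C=CC=C1
Why: Petasis methylenation, in which thermolysis of Cp2TiMe2 gives titanocene methylidene and this turns an ester carbonyl into a 1,1-disubstituted enol ether under non-acidic conditions; of the four ester carbonyls only that of the side-chain ester carries an unbranched acyl carbon, while each tert-butyl ester is shielded by its tert-alkoxy group and a branched or fully substituted α-carbon.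

Step 15
Reactants: 24 tri-tert-butyl (1S,2S,3R)-1-{[(5E,7S)-5,7-dimethyl-8-phenylocta-1,5-dien-2-yl]oxy}-2,3-bis(trimethylsilyloxy)hex-5-ene-1,2,3-tricarboxylate
Product: 25 tri-tert-butyl (2S,3S,4R)-7-[(3E,5S)-3,5-dimethyl-6-phenylhex-3-en-1-yl]-3,4-bis(trimethylsilyloxy)-2,3,4,5-tetrahydrooxepine-2,3,4-tricarboxylate
Conditions: second-generation Grubbs catalyst [RuCl2(=CHPh)(PCy3)(H2IMes)] (10 mol %), toluene, 70 °C, Ar sparge
Reagents that add atoms: none
Why: Ring-closing metathesis of the terminal alkene with the 1,1-disubstituted enol ether, a known way to six- and seven-membered cyclic enol ethers; the ruthenium alkylidene should load on the terminal alkene and close onto the enol ether with loss of ethene to give the C1=C7 bond of the seven-membered ring, and the trisubstituted side-chain alkene is too hindered to take part.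

Step 16
Reactants: 25 tri-tert-butyl (2S,3S,4R)-7-[(3E,5S)-3,5-dimethyl-6-phenylhex-3-en-1-yl]-3,4-bis(trimethylsilyloxy)-2,3,4,5-tetrahydrooxepine-2,3,4-tricarboxylate
Product: 27 tri-tert-butyl (1S,3S,4S,5R)-1-[(3E,5S)-3,5-dimethyl-6-phenylhex-3-en-1-yl]-4-hydroxy-2,8-dioxabicyclo[3.2.1]octane-3,4,5-tricarboxylate, via oxepene diol 26 (not isolated)
Conditions: CSA (0.2 equiv), MeOH–CH2Cl2 (1:5), 0 °C to rt; then solvent exchange, CSA, CH2Cl2, rt
Reagents that add atoms: none
Why: Methanolic CSA should cleave both tertiary trimethylsilyl ethers and protonate the enol ether at C7 (the carbon β to O2), giving an oxocarbenium ion at C1 stabilised by O2; the C5 hydroxyl, held across the seven-membered ring, then adds to C1 and closes the tetrahydrofuran ring in a 5-exo-trig manner, with the C1=O2 bond of the cation outside the new ring. The closest known reaction type is the acid-catalysed addition of a hydroxyl to a cyclic enol ether to give a ketal, run here transannularly. C1 is the only new stereocentre and is fixed by the bridge: O8 is bonded to C5 and can reach C1 only from the face of the oxepane on which it sits, so the (1S) configuration follows from C5. The step needs the C5 hydroxyl and not the C4 hydroxyl to end up on C1; ketal formation is reversible under the acid, so the 6,8-dioxabicyclo[3.2.1]octane from C4–O attack, or a methyl ketal from capture by solvent, should drain into the 2,8-isomer once methanol is removed and the mixture is stirred with CSA in CH2Cl2. The tert-butyl esters and the trisubstituted side-chain alkene should not respond to this weak acid.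

Step 17
Reactants: 27 tri-tert-butyl (1S,3S,4S,5R)-1-[(3E,5S)-3,5-dimethyl-6-phenylhex-3-en-1-yl]-4-hydroxy-2,8-dioxabicyclo[3.2.1]octane-3,4,5-tricarboxylate
Product: 28 (1S,3S,4S,5R)-1-[(3E,5S)-3,5-dimethyl-6-phenylhex-3-en-1-yl]-4-hydroxy-2,8-dioxabicyclo[3.2.1]octane-3,4,5-tricarboxylic acid
Conditions: CF3CO2H–CH2Cl2 (1:4), 0 °C to rt
Reagents that add atoms: none
Why: Acidolysis of the three tert-butyl esters by loss of 2-methylpropene; the 2,8-dioxabicyclo[3.2.1]octane ketal is the stable form under acid and the tertiary hydroxyl is deactivated by two flanking carboxyl groups, so only the esters should change.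

**Compound list**

1 | methyl (S)-3-hydroxy-2-methylpropanoate | COC(=O)[C@@H](C)CO | starting material
2 | methyl (R)-3-iodo-2-methylpropanoate | COC(=O)[C@@H](C)CI | intermediate
3 | iodobenzene | Ic1ccccc1 | starting material
4 | [(2R)-3-methoxy-2-methyl-3-oxopropyl]zinc iodide | COC(=O)[C@@H](C)C[Zn]I | intermediate (not isolated)
5 | methyl (S)-2-methyl-3-phenylpropanoate | COC(=O)[C@@H](C)Cc1ccccc1 | intermediate
6 | (S)-2-methyl-3-phenylpropanal | O=C[C@@H](C)Cc1ccccc1 | intermediate
7 | isopropenylmagnesium bromide | CC(=C)[Mg]Br | starting material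
8 | (3RS,4S)-2,4-dimethyl-5-phenylpent-1-en-3-ol | C=C(C)C(O)[C@@H](C)Cc1ccccc1 | intermediate
9 | triethyl orthoacetate | CCOC(C)(OCC)OCC | starting material
10 | mixed ketene acetal of 8, O-(1-ethoxyethenyl) ether of (3RS,4S)-2,4-dimethyl-5-phenylpent-1-en-3-ol | C=C(OCC)OC(C(C)=C)[C@@H](C)Cc1ccccc1 | intermediate (not isolated)
11 | ethyl (4E,6S)-4,6-dimethyl-7-phenylhept-4-enoate | CCOC(=O)CC/C(C)=C/[C@@H](C)Cc1ccccc1 | intermediate
12 | (4E,6S)-4,6-dimethyl-7-phenylhept-4-enoic acid | OC(=O)CC/C(C)=C/[C@@H](C)Cc1ccccc1 | intermediate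
13 | D-tartaric acid, (2S,3S)-2,3-dihydroxybutanedioic acid | O[C@@H]([C@H](O)C(=O)O)C(=O)O | starting material
14 | di-tert-butyl D-tartrate, di-tert-butyl (2S,3S)-2,3-dihydroxybutanedioate | O[C@@H]([C@H](O)C(=O)OC(C)(C)C)C(=O)OC(C)(C)C | intermediate
15 | di-tert-butyl (4S,5S)-2-methoxy-1,3-dioxolane-4,5-dicarboxylate | COC1O[C@H](C(=O)OC(C)(C)C)[C@@H](C(=O)OC(C)(C)C)O1 | intermediate
16 | tert-butyl chlorooxoacetate | CC(C)(C)OC(=O)C(=O)Cl | starting material
17 | lithium enolate of 15 (one ring ester as its lithium enolate, the other ring carbon still S) | [Li]OC(OC(C)(C)C)=C1OC(OC)O[C@@H]1C(=O)OC(C)(C)C | intermediate (not isolated)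
18 | tert-butyl 2-[(4S,5S)-4,5-bis(tert-butoxycarbonyl)-2-methoxy-1,3-dioxolan-4-yl]-2-oxoacetate (both epimers at the orthoester carbon) | O=C(C(=O)OC(C)(C)C)[C@](O1)(C(=O)OC(C)(C)C)[C@@H](C(=O)OC(C)(C)C)OC1OC | intermediate
19 | allylmagnesium bromide | C=CC[Mg]Br | starting material
20 | tert-butyl (2R)-2-[(4S,5S)-4,5-bis(tert-butoxycarbonyl)-2-methoxy-1,3-dioxolan-4-yl]-2-hydroxypent-4-enoate (both epimers at the orthoester carbon) | C=CC[C@@](C(=O)OC(C)(C)C)(O)[C@](O1)(C(=O)OC(C)(C)C)[C@@H](C(=O)OC(C)(C)C)OC1OC | intermediate
21 | tri-tert-butyl (1S,2S,3R)-1,2,3-trihydroxyhex-5-ene-1,2,3-tricarboxylate | C=CC[C@@](C(=O)OC(C)(C)C)(O)[C@](O)(C(=O)OC(C)(C)C)[C@@H](C(=O)OC(C)(C)C)O | intermediate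
22 | tri-tert-butyl (1S,2S,3R)-1-{[(4E,6S)-4,6-dimethyl-7-phenylhept-4-enoyl]oxy}-2,3-dihydroxyhex-5-ene-1,2,3-tricarboxylate | C=CC[C@@](C(=O)OC(C)(C)C)(O)[C@](O)(C(=O)OC(C)(C)C)[C@@H](C(=O)OC(C)(C)C)OC(=O)CC/C(C)=C/[C@@H](C)Cc1ccccc1 | intermediate
23 | tri-tert-butyl (1S,2S,3R)-1-{[(4E,6S)-4,6-dimethyl-7-phenylhept-4-enoyl]oxy}-2,3-bis(trimethylsilyloxy)hex-5-ene-1,2,3-tricarboxylate | C=CC[C@@](C(=O)OC(C)(C)C)(O[Si](C)(C)C)[C@](O[Si](C)(C)C)(C(=O)OC(C)(C)C)[C@@H](C(=O)OC(C)(C)C)OC(=O)CC/C(C)=C/[C@@H](C)Cc1ccccc1 | intermediate
24 | tri-tert-butyl (1S,2S,3R)-1-{[(5E,7S)-5,7-dimethyl-8-phenylocta-1,5-dien-2-yl]oxy}-2,3-bis(trimethylsilyloxy)hex-5-ene-1,2,3-tricarboxylate | C=CC[C@@](C(=O)OC(C)(C)C)(O[Si](C)(C)C)[C@](O[Si](C)(C)C)(C(=O)OC(C)(C)C)[C@@H](C(=O)OC(C)(C)C)OC(=C)CC/C(C)=C/[C@@H](C)Cc1ccccc1 | intermediate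
25 | tri-tert-butyl (2S,3S,4R)-7-[(3E,5S)-3,5-dimethyl-6-phenylhex-3-en-1-yl]-3,4-bis(trimethylsilyloxy)-2,3,4,5-tetrahydrooxepine-2,3,4-tricarboxylate | C/C(=C\[C@@H](C)Cc1ccccc1)CCC1=CC[C@](O[Si](C)(C)C)(C(=O)OC(C)(C)C)[C@](O[Si](C)(C)C)(C(=O)OC(C)(C)C)[C@@H](C(=O)OC(C)(C)C)O1 | intermediate (key-step precursor)
26 | tri-tert-butyl (2S,3S,4R)-7-[(3E,5S)-3,5-dimethyl-6-phenylhex-3-en-1-yl]-3,4-dihydroxy-2,3,4,5-tetrahydrooxepine-2,3,4-tricarboxylate | C/C(=C\[C@@H](C)Cc1ccccc1)CCC1=CC[C@](O)(C(=O)OC(C)(C)C)[C@](O)(C(=O)OC(C)(C)C)[C@@H](C(=O)OC(C)(C)C)O1 | intermediate (not isolated)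
27 | tri-tert-butyl (1S,3S,4S,5R)-1-[(3E,5S)-3,5-dimethyl-6-phenylhex-3-en-1-yl]-4-hydroxy-2,8-dioxabicyclo[3.2.1]octane-3,4,5-tricarboxylate | C/C(=C\[C@@H](C)Cc1ccccc1)CC[C@@]12CC[C@@](C(=O)OC(C)(C)C)(O1)[C@](O)(C(=O)OC(C)(C)C)[C@@H](C(=O)OC(C)(C)C)O2 | intermediate (key-step product)
28 | (1S,3S,4S,5R)-1-[(3E,5S)-3,5-dimethyl-6-phenylhex-3-en-1-yl]-4-hydroxy-2,8-dioxabicyclo[3.2.1]octane-3,4,5-tricarboxylic acid | C/C(=C\[C@@H](C)Cc1ccccc1)CC[C@@]12CC[C@@](C(=O)O)(O1)[C@](O)(C(=O)O)[C@@H](C(=O)O)O2 | target

**Totals**

Total step count: 17.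
Longest linear sequence: 12 steps (steps 1–6, then 12–17, from methyl (S)-3-hydroxy-2-methylpropanoate). The core branch from D-tartaric acid runs 11 steps (7–17).

**Steps most likely to fail**

1. Step 10. What may go wrong: the allyl group is transferred to both faces of the ketone, or mainly to the unwanted one. The six-membered magnesium chelate that is meant to fix the C4–C5 rotamer competes with chelation by the two keto-ester oxygens or by the ring oxygen, and allyl Grignard reagents react almost without discrimination. Fallback: the C4–C5 bond and the C5 centre would be made in one aldol event and not by addition to a preformed ketone. The path sets out from 15. Enolate 17 (LiN(i-Pr)2, THF, −78 °C) would be added to tert-butyl 2-oxopent-4-enoate F1, which already carries the allyl group and would be made from 19 and di-tert-butyl oxalate at −78 °C. The aldol adduct is 20, where the route is rejoined. The enolate should again react on the face anti to the ring ester. The face of the keto ester is then chosen in a closed, metal-bridged six-membered transition state that can be tuned through the enolate counter-ion (Li, MgBr, ZnCl) and does not depend on how a ketone next to C4 is chelated.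

2. Step 9. What may go wrong: O-acylation of the enolate, addition of a second enolate to the newly formed ketone, or β-elimination of the enolate before it is trapped. Fallback: the two-carbon unit would be brought in at the aldehyde oxidation level. The path sets out from 15. Enolate 17 would be added at −78 °C to tert-butyl 2-oxoacetate F2 (from 14 by glycol cleavage with Pb(OAc)4), an aldol addition of the kind well known for tartrate ketal enolates. This should give tert-butyl 2-[(4R,5S)-4,5-bis(tert-butoxycarbonyl)-2-methoxy-1,3-dioxolan-4-yl]-2-hydroxyacetate F3 as a mixture at the carbinol carbon, with the ring carbons arranged as in 18. Oxidation of F3 with Dess–Martin periodinane buffered by NaHCO3 would then return to keto ester 18.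

3. Step 15. What may go wrong: the ruthenium alkylidene loads on the terminal alkene but fails to engage the crowded 1,1-disubstituted enol ether, so that alkene isomerisation or dimerisation takes over. Fallback: ring closure would be moved from ruthenium to titanium and from the enol ether to the ester. The path sets out from 23, which would be treated with the reduced titanium ethylidene reagent (TiCl4, TMEDA, Zn dust, PbCl2 cat., CH3CHBr2, THF–CH2Cl2, 0 to 65 °C; Takai–Utimoto olefinic-ester cyclisation). The titanium alkylidene formed at the terminal alkene should olefinate the side-chain ester carbonyl intramolecularly. The path comes back at 25; no new compound is isolated on it (F0).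

Further compounds
F1 | step 10 | tert-butyl 2-oxopent-4-enoate | C=CCC(=O)C(=O)OC(C)(C)C
F2 | step 9 | tert-butyl 2-oxoacetate | O=CC(=O)OC(C)(C)C
F3 | step 9 | tert-butyl 2-[(4R,5S)-4,5-bis(tert-butoxycarbonyl)-2-methoxy-1,3-dioxolan-4-yl]-2-hydroxyacetate | OC(C(=O)OC(C)(C)C)[C@](O1)(C(=O)OC(C)(C)C)[C@@H](C(=O)OC(C)(C)C)OC1OC
F0 | step 15 | none | none
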